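(The runs were computed on assumed constants, noise included.)

Doubling the time from 2.00 min to 4.00 min added 2.2 percentage points of D to Monday's flask, and this gain per doubling is the number to carry. In these flasks the catalyst X turns E into D, and the candidate steps also let D pass to L and L to Z, while X may go to Q or, two at a time, to J.

| flask | E | X | remark | time |
|---|---|---|---|---|
| Monday's | 0.11 M | 10 mol% | run made earlier |  |
| green | 0.060 M | 6 mol% |  | 20 min |
| teal | 0.20 M | 20 mol% |  | 20 min |
| ochre | 0.10 M | 10 mol% |  | 20 min |
| grey | 0.050 M | 3 mol% |  | 20 min |

Monday's run (percent of the E charged)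

| time / min | D / % |
|---|---|
| 0.333 | 6.1 |
| 1.00 | 9.1 |
| 2.00 | 11.2 |
| 3.00 | 12.4 |
| 4.00 | 13.4 |

(each reading ± 0.5 percentage points)

- candidate steps: X -> Q; D <-> L; L <-> Z; 2 X -> J; E + X <-> D + X
- no earlier run changes the charge of X; that part of a forecast is a guess

- ranking by amount of D, in percent of the E charged, from high to low, at 20 min (green / teal / ochre / grey)
- the amount of D, in percent of the E charged of the flask you put first, at 20 min
- the amount of D, in percent of the E charged of the flask you put last, at 20 min

Monday's readings seem to disagree with each other. D gained 6.1 % in the first 0.333 min but 1 point in the last minute, which looks like a flask stopping. Yet the doubling from 1.00 min to 2.00 min gave 2.1 points, about the same as the next one, given a scatter of 0.5 points on each reading. So over these readings D climbs by about equal steps on a logarithmic clock. If X dies by pairs, late X falls as one over time, and what counts is the product of X charged, in M, and time.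

My reckoning therefore counts doublings of that product from Monday's last reading, assuming that doubling X equals doubling time, which no earlier run tests. Teal lies 4.18 doublings up, which gives 22.6 %. Ochre lies 2.18 up and green 0.710 up. Grey lies 0.553 down, which gives 12.2 %.

The forecast says teal > ochre > green > grey, with teal at 21.5 % (17.5 % to 25 %) and grey at 12.1 % (9.5 % to 14 %), holding that “D grows logarithmically rather than levelling off or staying linear”. My teal stands 1.1 points above its figure, and the order is the same.

The flasks give teal > ochre > green > grey, with teal at 22.6 % and grey at 11.2 %, 1.00 point under my figure and inside the forecast's range.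

    X → Q (k = 3.50 × 10⁻⁶ s⁻¹)
    D ⇌ L (K = 0.600, k = 0.0141 s⁻¹)
    L ⇌ Z (K = 0.290, k = 0.00369 s⁻¹)
    2 X → J (k = 1.83 M⁻¹ s⁻¹)
    E + X ⇌ D + X, rate k5*[E]*[X] forward; the back reaction follows from the equilibrium constant (K = 1.60, k = 0.414 M⁻¹ s⁻¹)

The largest single effect on D in grey is the loss of two X to J, though it is not the whole story: with that step struck out, grey reaches 26.8 % of D instead of 11.2 %, and at 20.0 min grey holds 13.1 % of its catalyst as X and 86.7 % as J. Now take teal with 5 mol% of X, a quarter of its loading, which is two doublings down at 2.2 points each: the reckoning gives 18.2 %, and that flask stands at 18.4 %.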